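**Retrosynthetic overview**
1. Target 15 ⇐ β,γ‑unsaturated lactone 13: the last step makes the C8a–O bond and moves the alkene into conjugation (aerobic γ‑hydroxylation of the lactone dienolate).
2. 13 ⇐ triene ester 12 by an ester‑tethered intramolecular Diels–Alder reaction; ring B and the lactone form together (C9a–C3a and C4a–C4), ring C comes in with the diene.
3. 12 ⇐ tertiary cyclopentenol 8 + dienoic acid 9 (acyl C–O bond; this oxygen becomes the lactone oxygen).
4. 8 ⇐ enone 7 + methyl nucleophile; 7 ⇐ cyclopent‑2‑enone 4 + the N‑acyliminium ion made by Shono oxidation of (S)‑N‑acetyl‑2‑methylpiperidine (gives the cis‑2,6‑piperidine).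
5. Ring order: piperidine (bought) → ring A (bought) → ring C (bought) → ring B + lactone (one step) → C8a–OH.

Assumption: (S)‑2‑methylpiperidine, cyclopent‑2‑en‑1‑one and (E)‑3‑(cyclohex‑1‑en‑1‑yl)acrylic acid are bought as such.
Locants used for 13–15 and F3–F5: naphtho[2,3‑c]furan‑1‑one numbering (C1(=O), O2, C3, C3a, C4, C4a, C5–C8, C8a, C9, C9a); C10 (CH2 on C4) and C11 (CH on C3, bears the piperidine) close the cyclopentane C3–C3a–C4–C10–C11.

**Step 1**
Reactants: 1 (S)‑2‑methylpiperidine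
Product: 2 1‑[(2S)‑2‑methylpiperidin‑1‑yl]ethan‑1‑one
Conditions: Ac2O, Et3N, CH2Cl2, 0 °C → rt
Reagents that add atoms: acetic anhydride, CC(=O)OC(C)=O
Why: N‑acylation of the secondary amine; the stereocentre is untouched and the acetyl group is the one in the target.

**Step 2**
Reactants: 2 1‑[(2S)‑2‑methylpiperidin‑1‑yl]ethan‑1‑one
Product: 3 1‑[(6S)‑2‑methoxy‑6‑methylpiperidin‑1‑yl]ethan‑1‑one (both C2 epimers)
Conditions: –2e, graphite anode, Et4NOTs, MeOH, 0 °C, 2.5 F/mol, undivided cell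
Reagents that add atoms: methanol, CO
Why: Shono anodic α‑methoxylation; the amide radical cation loses a proton at the less substituted α‑carbon (CH2, not the methine), methanol traps the N‑acyliminium ion, and the (S)‑methyl centre is kept.

**Step 3**
Reactants: 3 1‑[(6S)‑2‑methoxy‑6‑methylpiperidin‑1‑yl]ethan‑1‑one; 4 cyclopent‑2‑en‑1‑one
Product: 7 (5R)‑5‑[(2S,6S)‑1‑acetyl‑6‑methylpiperidin‑2‑yl]cyclopent‑2‑en‑1‑one, via silyl dienol ether 5 (not isolated), via N‑acyliminium triflate 6 (not isolated)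
Conditions: 4, TIPSOTf (1.0 equiv), Et3N, CH2Cl2, 0 °C; then 3, TIPSOTf (0.2 equiv), –78 → –45 °C
Reagents that add atoms: none
Why: Mukaiyama–Mannich addition to a cyclic N‑acyliminium ion: A(1,3) strain with N‑acetyl holds the methyl group axial and axial attack on the half‑chair gives the 2,6‑cis piperidine, while the open antiperiplanar transition state (bulky TIPSO‑bearing enol carbon anti to the iminium nitrogen, the two hydrogens anti) is expected to set C5 of the enone as R.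

**Step 4**
Reactants: 7 (5R)‑5‑[(2S,6S)‑1‑acetyl‑6‑methylpiperidin‑2‑yl]cyclopent‑2‑en‑1‑one
Product: 8 (1R,5R)‑5‑[(2S,6S)‑1‑acetyl‑6‑methylpiperidin‑2‑yl]‑1‑methylcyclopent‑2‑en‑1‑ol (OH cis to the piperidinyl group)
Conditions: MeLi, anhydrous CeCl3, THF, –78 °C; aq. NH4Cl
Reagents that add atoms: methyllithium, [Li]C
Why: 1,2‑addition of the non‑basic organocerium reagent (Imamoto conditions) to the enone carbonyl without enolisation or attack on the amide; methyl enters anti to the C5 piperidinyl group, so the tertiary OH is cis to it.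

**Step 5**
Reactants: 8 (1R,5R)‑5‑[(2S,6S)‑1‑acetyl‑6‑methylpiperidin‑2‑yl]‑1‑methylcyclopent‑2‑en‑1‑ol; 9 (2E)‑3‑(cyclohex‑1‑en‑1‑yl)prop‑2‑enoic acid
Product: 12 (1R,5R)‑5‑[(2S,6S)‑1‑acetyl‑6‑methylpiperidin‑2‑yl]‑1‑methylcyclopent‑2‑en‑1‑yl (2E)‑3‑(cyclohex‑1‑en‑1‑yl)prop‑2‑enoate, via acid chloride 10 (not isolated), via potassium alkoxide 11 (not isolated)
Conditions: 9, (COCl)2, cat. DMF, CH2Cl2, 0 °C → rt, evaporate; 8, KHMDS, THF, –78 °C, then 10, –78 → 0 °C
Reagents that add atoms: none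
Why: O‑acylation of a hindered tertiary alkoxide with an acid chloride; the C–O bond made here becomes the O2–C1 bond of the lactone and the tether for step 6, and no stereocentre changes.

**Step 6**
Reactants: 12 (1R,5R)‑5‑[(2S,6S)‑1‑acetyl‑6‑methylpiperidin‑2‑yl]‑1‑methylcyclopent‑2‑en‑1‑yl (2E)‑3‑(cyclohex‑1‑en‑1‑yl)prop‑2‑enoate
Product: 13 (3R,3aS,4S,4aS,9aS,11R)‑11‑[(2S,6S)‑1‑acetyl‑6‑methylpiperidin‑2‑yl]‑3‑methyl‑3,4‑ethano‑3a,4,4a,5,6,7,8,9a‑octahydronaphtho[2,3‑c]furan‑1(3H)‑one (Δ8a,9; trans‑fused lactone, H‑9a anti to H‑3a)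
Conditions: o‑C6H4Cl2 (5 mM), BHT, solid K2CO3, 185 °C, sealed tube
Reagents that add atoms: none
Why: Ester‑tethered intramolecular Diels–Alder reaction of the himbacine type: the three‑atom tether can only deliver the diene to the cyclopentene face syn to the ester oxygen (C3a and C4 cis to O), and the exo mode (ring A turned away from the diene) gives H‑4a anti to H‑4 and the trans‑fused lactone; C9a is made planar again in step 7.

**Step 7**
Reactants: 13 (the β,γ‑unsaturated lactone from step 6)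
Product: 15 (3R,3aS,4S,4aS,8aS,11R)‑11‑[(2S,6S)‑1‑acetyl‑6‑methylpiperidin‑2‑yl]‑8a‑hydroxy‑3‑methyl‑3,4‑ethano‑3a,4,4a,5,6,7,8,8a‑octahydronaphtho[2,3‑c]furan‑1(3H)‑one (Δ9,9a; 8a‑OH anti to H‑4a), via hydroperoxide 14 (not isolated)
Conditions: KOt‑Bu (20 mol %), O2 (1 atm), P(OEt)3 (1.5 equiv), THF–DMSO 4:1, –20 → 0 °C
Reagents that add atoms: dioxygen, O=O
Why: Proposed new method: base‑catalytic aerobic isomerising γ‑hydroxylation of a β,γ‑unsaturated fused γ‑lactone — catalytic alkoxide removes the doubly activated H‑9a (either C9a epimer gives the same planar dienolate), electron transfer to O2 and C–O bond formation at the tertiary γ‑carbon C8a put the alkene into conjugation, P(OEt)3 reduces the hydroperoxide anion to the tertiary alkoxide, and that alkoxide deprotonates the next molecule of 13 (alkoxide relay, so base is catalytic); oxygen enters C8a axially, anti to H‑4a and away from the axial ring‑A carbon, which gives the trans‑decalin carbinol; closest known reaction type: γ‑hydroxylation of enone and butenolide dienolates with stoichiometric strong base, O2 and P(OEt)3, and carbonate‑catalysed aerobic α‑hydroxylation of ketones.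

**Compound list**
1 | (S)‑2‑methylpiperidine | C[C@H]1CCCCN1 | starting material
2 | 1‑[(2S)‑2‑methylpiperidin‑1‑yl]ethan‑1‑one | CC(=O)N1[C@@H](C)CCCC1 | intermediate
3 | 1‑[(6S)‑2‑methoxy‑6‑methylpiperidin‑1‑yl]ethan‑1‑one (C2 epimers) | CC(=O)N1[C@@H](C)CCCC1OC | intermediate
4 | cyclopent‑2‑en‑1‑one | O=C1C=CCC1 | starting material
5 | (cyclopenta‑1,4‑dien‑1‑yloxy)tri(propan‑2‑yl)silane | CC(C)[Si](OC1=CCC=C1)(C(C)C)C(C)C | intermediate (not isolated)
6 | (2S)‑1‑acetyl‑2‑methyl‑2,3,4,5‑tetrahydropyridin‑1‑ium trifluoromethanesulfonate | CC(=O)[N+]1=CCCC[C@@H]1C.[O-]S(=O)(=O)C(F)(F)F | intermediate (not isolated)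
7 | (5R)‑5‑[(2S,6S)‑1‑acetyl‑6‑methylpiperidin‑2‑yl]cyclopent‑2‑en‑1‑one | CC(=O)N1[C@@H](C)CCC[C@H]1[C@H]1CC=CC1=O | intermediate
8 | (1R,5R)‑5‑[(2S,6S)‑1‑acetyl‑6‑methylpiperidin‑2‑yl]‑1‑methylcyclopent‑2‑en‑1‑ol | CC(=O)N1[C@@H](C)CCC[C@H]1[C@H]1CC=C[C@@]1(C)O | intermediate
9 | (2E)‑3‑(cyclohex‑1‑en‑1‑yl)prop‑2‑enoic acid | OC(=O)/C=C/C1=CCCCC1 | starting material
10 | (2E)‑3‑(cyclohex‑1‑en‑1‑yl)prop‑2‑enoyl chloride | ClC(=O)/C=C/C1=CCCCC1 | intermediate (not isolated)
11 | potassium (1R,5R)‑5‑[(2S,6S)‑1‑acetyl‑6‑methylpiperidin‑2‑yl]‑1‑methylcyclopent‑2‑en‑1‑olate | CC(=O)N1[C@@H](C)CCC[C@H]1[C@H]1CC=C[C@@]1(C)[O-].[K+] | intermediate (not isolated)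
12 | (1R,5R)‑5‑[(2S,6S)‑1‑acetyl‑6‑methylpiperidin‑2‑yl]‑1‑methylcyclopent‑2‑en‑1‑yl (2E)‑3‑(cyclohex‑1‑en‑1‑yl)prop‑2‑enoate | CC(=O)N1[C@@H](C)CCC[C@H]1[C@H]1CC=C[C@@]1(C)OC(=O)/C=C/C1=CCCCC1 | intermediate
13 | (3R,3aS,4S,4aS,9aS,11R)‑11‑[(2S,6S)‑1‑acetyl‑6‑methylpiperidin‑2‑yl]‑3‑methyl‑3,4‑ethano‑3a,4,4a,5,6,7,8,9a‑octahydronaphtho[2,3‑c]furan‑1(3H)‑one | CC(=O)N1[C@@H](C)CCC[C@H]1[C@H]1C[C@@H]2[C@H]3[C@H](C=C4CCCC[C@@H]24)C(=O)O[C@@]13C | intermediate
14 | 8a‑hydroperoxide of 15 (8aS; OOH in place of OH) | CC(=O)N1[C@@H](C)CCC[C@H]1[C@H]1C[C@@H]2[C@H]3C(=C[C@]4(OO)CCCC[C@@H]24)C(=O)O[C@@]13C | intermediate (not isolated)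
15 | (3R,3aS,4S,4aS,8aS,11R)‑11‑[(2S,6S)‑1‑acetyl‑6‑methylpiperidin‑2‑yl]‑8a‑hydroxy‑3‑methyl‑3,4‑ethano‑3a,4,4a,5,6,7,8,8a‑octahydronaphtho[2,3‑c]furan‑1(3H)‑one (CNP0529632.1) | CC(=O)N1[C@@H](C)CCC[C@H]1[C@H]1C[C@@H]2[C@H]3C(=C[C@]4(O)CCCC[C@@H]24)C(=O)O[C@@]13C | target

**Total step count:** 7. **Longest linear sequence:** 7 steps (1 → 15); 4 and 9 enter as bought materials.

**Three steps most likely to fail**

Step 3. The cis‑2,6 outcome has good precedent, but the configuration at C5 of the enone rests on an open transition state and may come out as a mixture; the iminium ion can also tautomerise to the enamide. The fallback resets that centre by protonation instead of by C–C bond formation. It sets out from 7 as its C5‑epimer mixture: soft enolisation (TBSOTf, Et3N, CH2Cl2, 0 °C) gives the common tert‑butyldimethylsilyl dienol ether F1, in which C5 is sp2. Kinetic protodesilylation (TBAF, AcOH, THF, –78 °C) then puts the proton on the face anti to the N‑acetyl nitrogen, because A(1,3) strain holds the piperidine C2–H in the diene plane next to the silyloxy group. This returns (5R)‑7, where the route is rejoined.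

Step 6. An unactivated cyclopentene and a planar ester tether make the cycloaddition slow, and at 185 °C the tertiary allylic ester may eliminate first; the exo preference is taken from the himbacine precedent. The fallback exchanges the ester tether for an sp3 acetal tether. It sets out from 12: reductive acetylation (DIBAL‑H, –78 °C; then Ac2O, pyridine, DMAP) gives the α‑acetoxy ether F2, which has no s‑trans ester rotamer to overcome and no acyloxy leaving group. Thermal cycloaddition (toluene, 140 °C) gives the lactol acetate F3, methanolysis (K2CO3, MeOH) gives the lactol F4, and oxidation (TPAP, NMO) returns lactone 13, where the route is rejoined.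

Step 7 (the new step). Oxygen may attack the α‑carbon C9a instead of C8a, the face selectivity at C8a is predicted and not proven, and the alkoxide relay may not turn over. The fallback uses known chemistry and sets out from 13: epoxidation (mCPBA, NaHCO3, CH2Cl2, 0 °C) occurs on the alkene face anti to H‑4a, the other face being shielded by the axial ring‑A carbon, and gives the 8a,9‑epoxide F5. DBU (CH2Cl2, rt) then deprotonates C9a and opens the epoxide by E1cB elimination (C9–O cleavage, C8a–O kept), which gives 15 directly; both C9a epimers converge.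

**Further compounds**
F1 | step 3 | 1‑[(2S,6S)‑2‑{2‑[(tert‑butyldimethylsilyl)oxy]cyclopenta‑1,3‑dien‑1‑yl}‑6‑methylpiperidin‑1‑yl]ethan‑1‑one | CC(=O)N1[C@@H](C)CCC[C@H]1C1=C(O[Si](C)(C)C(C)(C)C)C=CC1
F2 | step 6 | (2E)‑1‑{[(1R,5R)‑5‑[(2S,6S)‑1‑acetyl‑6‑methylpiperidin‑2‑yl]‑1‑methylcyclopent‑2‑en‑1‑yl]oxy}‑3‑(cyclohex‑1‑en‑1‑yl)prop‑2‑en‑1‑yl acetate (C1 epimers) | CC(=O)N1[C@@H](C)CCC[C@H]1[C@H]1CC=C[C@@]1(C)OC(OC(C)=O)/C=C/C1=CCCCC1
F3 | step 6 | lactol acetate of 13 (C1 is CH–OAc in place of C=O, C1 epimers; other centres as in 13) | CC(=O)N1[C@@H](C)CCC[C@H]1[C@H]1C[C@@H]2[C@H]3[C@H](C=C4CCCC[C@@H]24)C(OC(C)=O)O[C@@]13C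
F4 | step 6 | lactol of 13 (C1 is CH–OH in place of C=O, C1 epimers; other centres as in 13) | CC(=O)N1[C@@H](C)CCC[C@H]1[C@H]1C[C@@H]2[C@H]3[C@H](C=C4CCCC[C@@H]24)C(O)O[C@@]13C
F5 | step 7 | 8a,9‑epoxide of 13 (epoxide oxygen anti to H‑4a, syn to H‑3a and H‑4) | CC(=O)N1[C@@H](C)CCC[C@H]1[C@H]1C[C@@H]2[C@H]3[C@H]([C@H]5O[C@]54CCCC[C@@H]24)C(=O)O[C@@]13C
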